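**Plan**

1. Retrosynthetic cuts, in order: the C6–O–CH3 bond (leaving a C6 phenol); O1–C8a of the pyranone (key cut, giving an open-chain 1,3-diketone); C2–C3 (Claisen); then C4–C4a (Friedel–Crafts acetylation) and C1'–C2 (carboxylation of an aryllithium).
2. Structural feature used: C8a, the A-ring carbon bonded to O1, is para to the C6 oxygen and ortho to C4a, which carries the diketone chain. Both carbons ortho to C6 (C5 and C7) are methoxylated, so with C6–OH free, C8a is the only C–H site of the derived phenoxonium ion and lies within six-membered reach of the enol oxygen.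
3. Forward: rings A and B are bought (2,6-dimethoxyphenol and 2,3,4-trimethoxybenzaldehyde). The B-ring ester is made in steps 1–3, the A-ring methyl ketone in steps 4–5, the three-carbon chain is completed in step 6 and the phenol is uncovered in step 7.
4. Ring C, the only ring built, closes in step 8 by anodic dehydrogenative O1–C8a coupling; step 9 methylates the C6 hydroxyl.
5. Stereochemistry: none to control; the target is achiral and the sp3 C8a of the transient dienone is lost on tautomerisation.

Key step: step 8

Remark: the target has no stereocentre and no stereogenic double bond, so it is achiral and "single enantiomer" is read as the single constitution drawn.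

**Route**

Step 1
Reactants: 1 2,3,4-trimethoxybenzaldehyde
Product: 3 2,3,4-trimethoxyphenol, via 2,3,4-trimethoxyphenyl formate 2 (not isolated)
Conditions: mCPBA, CH2Cl2, 0 °C → rt; aq. NaHCO3 wash; then cat. K2CO3, MeOH, rt
Reagents that add atoms: mCPBA (3-chloroperbenzoic acid), O=C(OO)c1cccc(Cl)c1
Why: Dakin-type Baeyer–Villiger oxidation, in which the aryl group carrying ortho and para methoxy donors migrates in the Criegee adduct to give the aryl formate, which base-catalysed methanolysis should cleave to the phenol.

Step 2
Reactants: 3 2,3,4-trimethoxyphenol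
Product: 4 1,2,3,4-tetramethoxybenzene
Conditions: MeI, K2CO3, acetone, reflux
Reagents that add atoms: iodomethane, CI
Why: Williamson ether synthesis on an unhindered phenoxide.

Step 3
Reactants: 4 1,2,3,4-tetramethoxybenzene
Product: 6 methyl 2,3,4,5-tetramethoxybenzoate, via (2,3,4,5-tetramethoxyphenyl)lithium 5 (not isolated)
Conditions: n-BuLi, TMEDA, THF, 0 °C; then added by cannula to excess ClCO2Me, THF, −78 °C
Reagents that add atoms: methyl chloroformate, COC(=O)Cl
Why: methoxy-directed ortho-metalation at one of the two symmetry-equivalent C–H positions, followed by inverse addition to excess chloroformate so that the ester formed should not meet a second equivalent of aryllithium.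

Step 4
Reactants: 7 2,6-dimethoxyphenol; 8 benzyl bromide
Product: 9 2-(benzyloxy)-1,3-dimethoxybenzene
Conditions: K2CO3, DMF, 60 °C
Reagents that add atoms: none
Why: Williamson ether synthesis, the benzyl group being chosen because it survives the later strong base and is removed by neutral hydrogenolysis.

Step 5
Reactants: 9 2-(benzyloxy)-1,3-dimethoxybenzene
Product: 10 1-[3-(benzyloxy)-2,4-dimethoxyphenyl]ethan-1-one
Conditions: AcCl, SnCl4, CH2Cl2, −20 → 0 °C
Reagents that add atoms: acetyl chloride, CC(=O)Cl
Why: Friedel–Crafts acylation, which on 1,2,3-trialkoxybenzenes goes para to one terminal alkoxy group and ortho to the other because the central alkoxy group is twisted out of conjugation, while the mild Lewis acid at low temperature should spare the benzyl ether, which is not ortho to the new carbonyl.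

Step 6
Reactants: 10 1-[3-(benzyloxy)-2,4-dimethoxyphenyl]ethan-1-one; 6 methyl 2,3,4,5-tetramethoxybenzoate
Product: 11 1-[3-(benzyloxy)-2,4-dimethoxyphenyl]-3-(2,3,4,5-tetramethoxyphenyl)propane-1,3-dione
Conditions: NaH, THF, reflux; then 1 M HCl
Reagents that add atoms: none
Why: crossed Claisen condensation of a methyl ketone enolate with a non-enolisable aryl ester, driven forward by deprotonation of the 1,3-diketone as it forms.

Step 7
Reactants: 11 1-[3-(benzyloxy)-2,4-dimethoxyphenyl]-3-(2,3,4,5-tetramethoxyphenyl)propane-1,3-dione
Product: 12 1-(3-hydroxy-2,4-dimethoxyphenyl)-3-(2,3,4,5-tetramethoxyphenyl)propane-1,3-dione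
Conditions: H2 (1 atm), 10% Pd/C, EtOAc, rt
Reagents that add atoms: none
Why: catalytic hydrogenolysis of a benzyl aryl ether, under neutral ambient-pressure conditions that should leave the enolised diketone and the methyl ethers untouched.

Step 8
Reactants: 12 1-(3-hydroxy-2,4-dimethoxyphenyl)-3-(2,3,4,5-tetramethoxyphenyl)propane-1,3-dione
Product: 14 6-hydroxy-5,7-dimethoxy-2-(2,3,4,5-tetramethoxyphenyl)-4H-chromen-4-one, via 5,7-dimethoxy-2-(2,3,4,5-tetramethoxyphenyl)-8aH-chromene-4,6-dione 13 (not isolated)
Conditions: constant current, 2.1 F/mol, boron-doped diamond anode, stainless-steel cathode, undivided narrow-gap flow cell, 0.02 M in 1,1,1,3,3,3-hexafluoropropan-2-ol (HFIP), Bu4NPF6 (0.05 M), rt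
Reagents that add atoms: none
Why: Proposed new method: the 2,6-dimethoxyphenol unit is the most easily oxidised site of 12 (the B ring is an acyl-deactivated aryl ether without a free hydroxyl and the diketone stays neutral in base-free HFIP), so the anode should take two electrons and a proton from it to give a phenoxonium ion with positive charge at the para carbon, the future C8a; the enol oxygen of the B-ring-side carbonyl, tethered through C4a, adds there to give dienone 13, which tautomerises to the aromatic phenol 14 while hydrogen is evolved at the cathode. The closest known reactions are the para-selective anodic dehydrogenative couplings of 2,6-disubstituted phenols in HFIP and the oxidative cyclisation of 3'-hydroxybenzophenones to xanthones, but an enol oxygen has not been shown as the nucleophile. The pyranone closes by a six-membered O-attack on a ring carbon of the cation, formally 6-endo-trig when counted against the C4a=C8a bond, and the only other internal nucleophiles, C3 and the C4 carbonyl oxygen, could reach the ring only through four-membered transition states. No stereocentre is created in 14, since C8a is sp3 only in the transient racemic dienone 13. The selectivity required is attack at the unsubstituted para carbon and not at the methoxylated ortho carbon C5, which is also within six-membered reach: ipso addition there leads to a quinone monoketal that cannot aromatise and should reopen in the acidic fluorinated alcohol, whereas para addition is made irreversible by tautomerisation. Dilution should suppress para–para dimerisation of the phenoxyl radical, and passing only about 2.1 F/mol in a single pass through the flow cell should limit further oxidation of the para-alkoxyphenol product.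

Step 9
Reactants: 14 6-hydroxy-5,7-dimethoxy-2-(2,3,4,5-tetramethoxyphenyl)-4H-chromen-4-one
Product: 15 agehoustin B, 5,6,7-trimethoxy-2-(2,3,4,5-tetramethoxyphenyl)-4H-chromen-4-one
Conditions: MeI, K2CO3, acetone, reflux
Reagents that add atoms: iodomethane, CI
Why: Williamson O-methylation of the only acidic hydroxyl in the molecule, which should proceed despite the two flanking methoxy groups because the electrophile is small.

**Compound list**

1 | 2,3,4-trimethoxybenzaldehyde | COc1ccc(C=O)c(OC)c1OC | starting material
2 | 2,3,4-trimethoxyphenyl formate | COc1ccc(OC=O)c(OC)c1OC | intermediate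
3 | 2,3,4-trimethoxyphenol | COc1ccc(O)c(OC)c1OC | intermediate
4 | 1,2,3,4-tetramethoxybenzene | COc1ccc(OC)c(OC)c1OC | intermediate
5 | (2,3,4,5-tetramethoxyphenyl)lithium | [Li]c1cc(OC)c(OC)c(OC)c1OC | intermediate
6 | methyl 2,3,4,5-tetramethoxybenzoate | COC(=O)c1cc(OC)c(OC)c(OC)c1OC | intermediate
7 | 2,6-dimethoxyphenol | COc1cccc(OC)c1O | starting material
8 | benzyl bromide | BrCc1ccccc1 | starting material
9 | 2-(benzyloxy)-1,3-dimethoxybenzene | COc1cccc(OC)c1OCc1ccccc1 | intermediate
10 | 1-[3-(benzyloxy)-2,4-dimethoxyphenyl]ethan-1-one | COc1ccc(C(C)=O)c(OC)c1OCc1ccccc1 | intermediate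
11 | 1-[3-(benzyloxy)-2,4-dimethoxyphenyl]-3-(2,3,4,5-tetramethoxyphenyl)propane-1,3-dione | COc1ccc(C(=O)CC(=O)c2cc(OC)c(OC)c(OC)c2OC)c(OC)c1OCc1ccccc1 | intermediate
12 | 1-(3-hydroxy-2,4-dimethoxyphenyl)-3-(2,3,4,5-tetramethoxyphenyl)propane-1,3-dione | COc1ccc(C(=O)CC(=O)c2cc(OC)c(OC)c(OC)c2OC)c(OC)c1O | intermediate
13 | 5,7-dimethoxy-2-(2,3,4,5-tetramethoxyphenyl)-8aH-chromene-4,6-dione (racemic, transient) | COC1=CC2OC(c3cc(OC)c(OC)c(OC)c3OC)=CC(=O)C2=C(OC)C1=O | intermediate
14 | 6-hydroxy-5,7-dimethoxy-2-(2,3,4,5-tetramethoxyphenyl)-4H-chromen-4-one | COc1cc(-c2cc(=O)c3c(OC)c(O)c(OC)cc3o2)c(OC)c(OC)c1OC | intermediate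
15 | agehoustin B, 5,6,7-trimethoxy-2-(2,3,4,5-tetramethoxyphenyl)-4H-chromen-4-one | COc1cc(-c2cc(=O)c3c(OC)c(OC)c(OC)cc3o2)c(OC)c(OC)c1OC | target

**Step count and risks**

Total step count: 9 steps. Longest linear sequence: 7 steps (steps 1, 2, 3, 6, 7, 8, 9 from 2,3,4-trimethoxybenzaldehyde); the A-ring branch (steps 4, 5) joins at step 6.

Steps most likely to fail:

Step 8 (the new method). What may go wrong: electron transfer from the B ring or the enol instead of the phenol, para–para dimerisation of the phenoxyl radical, ipso trapping at the methoxylated C5 to a quinone monoketal that cannot rearomatise, or further oxidation of the product phenol. The fallback uses known chemistry, sets out from 6 and returns at 15; the pyranone oxygen is brought in with the A ring instead of being attached oxidatively. Commercial 3,4,5-trimethoxyphenol would be C-acetylated ortho to its hydroxyl (AcOH, BF3·OEt2, 90 °C) to 1-(6-hydroxy-2,3,4-trimethoxyphenyl)ethan-1-one F1. Claisen condensation of its dianion with ester 6 (NaH, THF, reflux) should give 1-(6-hydroxy-2,3,4-trimethoxyphenyl)-3-(2,3,4,5-tetramethoxyphenyl)propane-1,3-dione F2. Acid-catalysed cyclodehydration of this ortho-hydroxyaryl diketone (cat. H2SO4, AcOH, 100 °C) should deliver 15 directly, so that steps 4–9 are no longer needed.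

Step 5. What may go wrong: Lewis-acid cleavage or migration of the benzyl group, or chelation-assisted loss of the methyl group ortho to the new carbonyl. The fallback sets out from 9 and returns at 10; the acetyl group is introduced through an organometallic instead of an acylium ion. NBS in MeCN at 0 °C should brominate 9 at the same ring position to give 3-(benzyloxy)-1-bromo-2,4-dimethoxybenzene F3. Bromine–lithium exchange (n-BuLi, THF, −78 °C) would give [3-(benzyloxy)-2,4-dimethoxyphenyl]lithium F4, which is quenched with N-methoxy-N-methylacetamide to give 10 after aqueous NH4Cl work-up.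

Step 6. What may go wrong: slow addition of the enolate to the hindered, electron-rich ester, self-condensation of the ketone, or retro-Claisen cleavage of the product by methoxide at reflux. The fallback sets out from 10, takes its aryl partner from 4 and returns at 11; the C2–C3 bond is made by aldol addition and the oxidation level adjusted afterwards. Rieche formylation of 4 (Cl2CHOMe, TiCl4, CH2Cl2, 0 °C) should give 2,3,4,5-tetramethoxybenzaldehyde F5. The lithium enolate of 10 (LDA, THF, −78 °C) should add to it to give racemic 1-[3-(benzyloxy)-2,4-dimethoxyphenyl]-3-hydroxy-3-(2,3,4,5-tetramethoxyphenyl)propan-1-one F6, and Dess–Martin oxidation of the secondary alcohol (CH2Cl2, rt) should give 11.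

**Further compounds**

F1 | step 8 | 1-(6-hydroxy-2,3,4-trimethoxyphenyl)ethan-1-one | CC(=O)c1c(O)cc(OC)c(OC)c1OC
F2 | step 8 | 1-(6-hydroxy-2,3,4-trimethoxyphenyl)-3-(2,3,4,5-tetramethoxyphenyl)propane-1,3-dione | COc1cc(O)c(C(=O)CC(=O)c2cc(OC)c(OC)c(OC)c2OC)c(OC)c1OC
F3 | step 5 | 3-(benzyloxy)-1-bromo-2,4-dimethoxybenzene | COc1ccc(Br)c(OC)c1OCc1ccccc1
F4 | step 5 | [3-(benzyloxy)-2,4-dimethoxyphenyl]lithium | [Li]c1ccc(OC)c(OCc2ccccc2)c1OC
F5 | step 6 | 2,3,4,5-tetramethoxybenzaldehyde | COc1cc(C=O)c(OC)c(OC)c1OC
F6 | step 6 | 1-[3-(benzyloxy)-2,4-dimethoxyphenyl]-3-hydroxy-3-(2,3,4,5-tetramethoxyphenyl)propan-1-one (racemic) | COc1ccc(C(=O)CC(O)c2cc(OC)c(OC)c(OC)c2OC)c(OC)c1OCc1ccccc1
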